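**Retrosynthetic overview**
1. The target is cut into two molecules of one cis‑fused Diels–Alder adduct (26 of the 30 skeletal carbons) plus four one‑carbon units (C26 from MeI, C27 from CH2O, C11 from a methylenation reagent, C12 from CH2I2). The last two disconnections are C14–C27 (6‑endo radical closure of ring C) and C11–C12 (B‑alkyl Suzuki coupling of left half 15 with right half 27).
2. Right half: ring D is made by a one‑carbon ring expansion (C12 inserted between C13 and C14) of the six‑membered carvone ring of the adduct, then taken to the 1,3‑dione and its 12‑iodo‑14‑benzyloxy enone. Left half: the C8 quaternary centre (C26, C27) and the 3β‑OMe are installed on the same adduct and the C9 carbonyl is methylenated.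
3. Key disconnection (ring A, and identically ring E): C1–C10 and C4–C5 (C19–C18 and C22–C17) by [4+2] addition of the diene C1=C2–C3(OSi)=C4Me2 to the C5=C10 enone of (S)‑carvone, whose carbonyl carbon becomes C9 (C13).
4. Enabling feature: ring A is a C3‑oxygenated, C4‑gem‑dimethyl cyclohexane cis‑fused to ring B at C5(H)–C10(CH3), with C9 next to C10 free to be a carbonyl in the precursor. Ring E repeats this array (O at C21, Me2 at C22, C17(H)–C18(CH3) cis, C13 ketone) with the same absolute configuration, so one adduct serves both ends; the isopropenyl group of carvone is a traceless control element.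
5. Ring order: A (with B) and E (with six‑membered D) in the key step, then D expanded to seven, then union of the halves, then C.

Key step: step 2

Remark: the stereodescriptors of the SMILES are taken literally; with triterpenoid locants (ring D = C12–C18, C27 = CH2 between C8 and C14, C11 = CH2 between C9 and C12) and β = the face of the C10 methyl they read 3β‑OMe, 5β‑H, 8β‑Me, 9β‑H, 10β‑Me, 12α‑H, 14β‑OH, 17α‑H, 18α‑Me, 21β‑OH (A/B, B/C and D/E cis, C/D trans); bicyclic intermediates are named as decalins with these locants, and 4‑methylpent‑1‑en‑3‑one and (S)‑carvone are taken as commercial.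

Abbreviations: TBS = tert‑butyldimethylsilyl, TMS = trimethylsilyl, Bn = benzyl.

**Step 1**
Reactants: 1 4‑methylpent‑1‑en‑3‑one
Product: 2 3‑(TBS‑oxy)‑4‑methylpenta‑1,3‑diene
Conditions: TBSOTf, Et3N, CH2Cl2, 0 °C
Reagents that add atoms: tert‑butyldimethylsilyl triflate (CC(C)(C)[Si](C)(C)OS(=O)(=O)C(F)(F)F)
Why: Soft enolization and O‑silylation (silyl enol ether formation) at the only enolizable position, the isopropyl methine, should give the 2‑silyloxydiene regiospecifically.

**Step 2**
Reactants: 2 3‑(TBS‑oxy)‑4‑methylpenta‑1,3‑diene; 3 (S)‑(+)‑carvone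
Product: 4 3‑(TBS‑oxy)‑7β‑isopropenyl‑4,4,10β‑trimethyl‑5β‑decal‑2‑en‑9‑one (cis‑fused adduct)
Conditions: AlBr3/AlMe3 (5:1, substoichiometric), PhMe/CH2Cl2, −10 °C → 0 °C; Et3N quench
Reagents that add atoms: none
Why: Lewis acid‑promoted normal‑demand Diels–Alder reaction, possibly asynchronous up to a Mukaiyama–Michael/Michael sequence, in which the aluminium‑complexed enone is attacked at its β‑carbon C5 by the fully substituted enol ether carbon C4 of the diene and the C1 terminus then bonds to the α‑carbon C10. The closest known reaction type is the mixed AlBr3/AlMe3‑catalysed Diels–Alder reaction of hindered 2‑silyloxydienes with 2‑methylcycloalk‑2‑enones, which gives cis‑fused decalones with adjacent quaternary carbons. Ring A (six‑membered) is closed by intermolecular [4+2] addition across C5=C10, suprafacial on both partners (in the stepwise limit a 6‑endo‑trig Michael closure). C5 is set by approach of the diene anti to the isopropenyl group at C7 of carvone, and C10 follows from suprafacial addition to the ring (Z)‑alkene, which enforces the cis A/B fusion with 5‑H, 10‑Me and isopropenyl on one face. The regiochemistry needed (gem‑dimethyl terminus to C5) is secured by polarity (enol ether carbon to enone β‑carbon) and by sterics (the alternative would join two fully substituted carbons); AlMe3 scavenges protic acid so that the silyl enol ether, which keeps the C3 and C9 oxygens differentiated, should survive.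

**Step 3**
Reactants: 4 3‑(TBS‑oxy)‑7β‑isopropenyl‑4,4,10β‑trimethyl‑5β‑decal‑2‑en‑9‑one
Product: 6 3‑(TBS‑oxy)‑7β‑isopropenyl‑4,4,8α,10β‑tetramethyl‑5β‑decal‑2‑en‑9‑one, via lithium enolate 5 (not isolated)
Conditions: LiN(iPr)2, THF, −78 °C; MeI, −78 °C → 0 °C
Reagents that add atoms: iodomethane (CI)
Why: Kinetic enolate alkylation; the C9 ketone can enolize only towards C8 because C10 is quaternary, the ring A silyl enol ether is inert to the amide base, and the C8 configuration is irrelevant since this centre is enolized again in step 4.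

**Step 4**
Reactants: 6 3‑(TBS‑oxy)‑7β‑isopropenyl‑4,4,8α,10β‑tetramethyl‑5β‑decal‑2‑en‑9‑one
Product: 9 8α‑(hydroxymethyl)‑7β‑isopropenyl‑4,4,8β,10β‑tetramethyl‑5β‑decalin‑3,9‑dione, via lithium enolate 7 (not isolated), via aldol silyl enol ether 8 (not isolated)
Conditions: LiN(iPr)2, THF, −78 °C → 0 °C; CH2O (gas), −78 °C; then aq. HCl (1 M), THF, 0 °C → rt
Reagents that add atoms: formaldehyde (C=O)
Why: Aldol addition of the tetrasubstituted C8=C9 enolate to monomeric formaldehyde, in which the electrophile should enter anti to the adjacent isopropenyl group at C7 (1,2‑induction), so that C27 becomes α and the methyl C26 β at the quaternary C8; the acidic work‑up hydrolyses the silyl enol ether to the C3 ketone.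

**Step 5**
Reactants: 9 8α‑(hydroxymethyl)‑7β‑isopropenyl‑4,4,8β,10β‑tetramethyl‑5β‑decalin‑3,9‑dione
Product: 11 8α‑(hydroxymethyl)‑4,4,8β,10β‑tetramethyl‑5β‑decalin‑3,9‑dione, via methoxy hydroperoxide 10 (not isolated)
Conditions: O3, MeOH/CH2Cl2, −78 °C; then FeSO4·7H2O, PhSH, −78 °C → rt
Reagents that add atoms: none
Why: Ozonolytic hydrodealkenylation; the α‑methoxy hydroperoxide is cleaved by divalent iron, β‑scission releases methyl acetate and a C7 radical that takes hydrogen from thiophenol, which deletes the control group without forming a stereocentre.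

**Step 6**
Reactants: 11 8α‑(hydroxymethyl)‑4,4,8β,10β‑tetramethyl‑5β‑decalin‑3,9‑dione
Product: 12 8α‑(iodomethyl)‑4,4,8β,10β‑tetramethyl‑5β‑decalin‑3,9‑dione
Conditions: I2, PPh3, imidazole, PhMe, 90 °C
Reagents that add atoms: iodine (II)
Why: Garegg–Samuelsson iodination (iodide displacement of the alkoxyphosphonium ion), which is slow but workable at a neopentyl primary carbon at this temperature and touches no stereocentre.

**Step 7**
Reactants: 12 8α‑(iodomethyl)‑4,4,8β,10β‑tetramethyl‑5β‑decalin‑3,9‑dione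
Product: 13 3β‑hydroxy‑8α‑(iodomethyl)‑4,4,8β,10β‑tetramethyl‑5β‑decalin‑9‑one
Conditions: (R)‑Me‑CBS [(R)‑1‑methyl‑3,3‑diphenyltetrahydro‑1H,3H‑pyrrolo[1,2‑c][1,3,2]oxazaborole] (0.2 equiv), BH3·SMe2, THF, −20 °C
Reagents that add atoms: none
Why: Corey–Bakshi–Shibata reduction; the C9 ketone lies between two quaternary carbons and should be inert, while the (R)‑catalyst (large group CMe2, small group CH2) delivers hydride to the α face of the C3 carbonyl and sets the 3β‑alcohol by reagent control.

**Step 8**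
Reactants: 13 3β‑hydroxy‑8α‑(iodomethyl)‑4,4,8β,10β‑tetramethyl‑5β‑decalin‑9‑one
Product: 14 8α‑(iodomethyl)‑3β‑methoxy‑4,4,8β,10β‑tetramethyl‑5β‑decalin‑9‑one
Conditions: NaH, MeI, THF/DMF, 0 °C → rt
Reagents that add atoms: iodomethane (CI)
Why: Williamson O‑methylation; the C9 ketone has no α‑hydrogen and the neopentyl iodide does not undergo substitution, so only the alkoxide should react.

**Step 9**
Reactants: 14 8α‑(iodomethyl)‑3β‑methoxy‑4,4,8β,10β‑tetramethyl‑5β‑decalin‑9‑one
Product: 15 8α‑(iodomethyl)‑3β‑methoxy‑4,4,8β,10β‑tetramethyl‑9‑methylene‑5β‑decalin (left half)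
Conditions: Cp2Ti(μ‑CH2)(μ‑Cl)AlMe2, pyridine (cat.), THF/PhMe, −40 °C → rt
Reagents that add atoms: Tebbe reagent (C[Al-]1(C)C[Ti](C2C=CC=C2)(C2C=CC=C2)[Cl+]1)
Why: Tebbe methylenation; the small, oxophilic titanium methylidene olefinates hindered non‑enolizable ketones where phosphorus ylides fail, and it supplies C11 without forming a stereocentre.

**Step 10**
Reactants: 4 3‑(TBS‑oxy)‑7β‑isopropenyl‑4,4,10β‑trimethyl‑5β‑decal‑2‑en‑9‑one
Product: 16 7β‑isopropenyl‑4,4,10β‑trimethyl‑5β‑decalin‑3,9‑dione (right‑half locants: C3=C21, C4=C22, C5=C17, C6=C16, C7=C15, C8=C14, C9=C13, C10=C18)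
Conditions: aq. HCl (1 M), THF, rt
Reagents that add atoms: none
Why: Acid hydrolysis of the silyl enol ether unmasks the second ketone; neither ring‑fusion centre is α to a carbonyl, so the cis fusion cannot epimerize.

**Step 11**
Reactants: 16 7β‑isopropenyl‑4,4,10β‑trimethyl‑5β‑decalin‑3,9‑dione
Product: 18 17α‑H‑18α,22,22‑trimethyl bicyclic 13,21‑dione (rings E and six‑membered D), via methoxy hydroperoxide 17 (not isolated)
Conditions: O3, MeOH/CH2Cl2, −78 °C; then FeSO4·7H2O, PhSH, −78 °C → rt
Reagents that add atoms: none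
Why: The same ozonolytic hydrodealkenylation as in step 5 removes the isopropenyl group from C15 through the C15 radical and thiol hydrogen transfer.

**Step 12**
Reactants: 18 17α‑H‑18α,22,22‑trimethyl bicyclic 13,21‑dione
Product: 19 21β‑hydroxy‑17α‑H‑18α,22,22‑trimethyl bicyclic 13‑ketone (OH trans to Me‑28)
Conditions: NaBH4 (0.35 equiv), MeOH/CH2Cl2, −40 °C
Reagents that add atoms: none
Why: Chemoselective borohydride reduction; the C21 carbonyl should be the more accessible one because C13 is shielded by the ring‑fusion quaternary carbon C18, and hydride should attack from the convex face (that of Me‑28 and H‑17), placing the hydroxyl trans to Me‑28.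

**Step 13**
Reactants: 19 21β‑hydroxy‑17α‑H‑18α,22,22‑trimethyl bicyclic 13‑ketone
Product: 20 13,21β‑bis(TMS‑oxy)‑17α‑H‑18α,22,22‑trimethyl bicyclic 13(14)‑ene
Conditions: Me3SiOTf, Et3N, CH2Cl2, 0 °C
Reagents that add atoms: trimethylsilyl triflate (C[Si](C)(C)OS(=O)(=O)C(F)(F)F)
Why: Soft enolization and silylation protect the alcohol and convert the C13 ketone into its only possible silyl enol ether (C13=C14), since C18 is quaternary.

**Step 14**
Reactants: 20 13,21β‑bis(TMS‑oxy)‑17α‑H‑18α,22,22‑trimethyl bicyclic 13(14)‑ene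
Product: 21 13,14‑methano (cyclopropane CH2 = C12, drawn syn to Me‑28) 13,21β‑bis(TMS‑oxy) bicycle
Conditions: Et2Zn, CH2I2, CH2Cl2, 0 °C → rt
Reagents that add atoms: diiodomethane (ICI)
Why: Simmons–Smith cyclopropanation (Furukawa modification) of the electron‑rich silyl enol ether delivers the carbon that becomes C12; the cyclopropane configuration is irrelevant because both of its stereocentres are destroyed in step 15.

**Step 15**
Reactants: 21 13,14‑methano 13,21β‑bis(TMS‑oxy) bicycle
Product: 23 21β‑hydroxy‑17α‑H‑18α,22,22‑trimethyl ring‑D cyclohept‑12(14)‑en‑13‑one, via chloro ketone 22 (not isolated)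
Conditions: FeCl3, DMF, 0 °C; aq. HCl work‑up; then NaOAc, MeOH, reflux
Reagents that add atoms: none
Why: Ito–Saegusa ring expansion; FeCl3 oxidizes the silyloxycyclopropane to an alkoxy radical that opens the internal C13–C14 bond, the ring‑enlarged C14 radical is chlorinated and acetate eliminates HCl, so C12 ends between C13 and C14 in a seven‑membered enone.

**Step 16**
Reactants: 23 21β‑hydroxy ring‑D cyclohept‑12(14)‑en‑13‑one
Product: 24 12,14‑epoxy‑21β‑hydroxy ring‑D cycloheptan‑13‑one (epoxide drawn syn to Me‑28)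
Conditions: H2O2 (30% aq.), NaOH, MeOH, 0 °C
Reagents that add atoms: hydrogen peroxide (OO)
Why: Weitz–Scheffer nucleophilic epoxidation of the enone; the epoxide configuration is irrelevant because both centres are removed in step 17.

**Step 17**
Reactants: 24 12,14‑epoxy‑21β‑hydroxy ring‑D cycloheptan‑13‑one
Product: 25 21β‑hydroxy ring‑D cycloheptane‑1,3‑dione (carbonyls at C13 and C14 flanking C12)
Conditions: Pd(PPh3)4 (5 mol %), Ph2PCH2CH2PPh2 (5 mol %), PhMe, 100 °C
Reagents that add atoms: none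
Why: Zerovalent‑palladium‑catalysed isomerization of an α,β‑epoxy ketone to a 1,3‑diketone (insertion into the Cα–O bond, β‑hydride elimination from C14, tautomerization) places the second carbonyl at C14.

**Step 18**
Reactants: 25 21β‑hydroxy ring‑D cycloheptane‑1,3‑dione
Product: 26 14‑benzyloxy‑21β‑hydroxy ring‑D cyclohept‑12(14)‑en‑13‑one
Conditions: BnOH, p‑TsOH·H2O (cat.), PhH, reflux (Dean–Stark)
Reagents that add atoms: benzyl alcohol (OCc1ccccc1)
Why: Acid‑catalysed vinylogous ester formation with water removal; the less hindered oxygen (on C14) should be etherified and the carbonyl next to quaternary C18 retained, as with other 4,4‑disubstituted cyclic 1,3‑diones.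

**Step 19**
Reactants: 26 14‑benzyloxy‑21β‑hydroxy ring‑D cyclohept‑12(14)‑en‑13‑one
Product: 27 14‑benzyloxy‑21β‑hydroxy‑12‑iodo ring‑D cyclohept‑12(14)‑en‑13‑one (right half)
Conditions: I2, pyridine, CH2Cl2, 0 °C → rt
Reagents that add atoms: iodine (II)
Why: Electrophilic α‑iodination of the electron‑rich β‑alkoxy enone at C12 gives the vinyl iodide needed for cross‑coupling.

**Step 20**
Reactants: 15 8α‑(iodomethyl)‑3β‑methoxy‑4,4,8β,10β‑tetramethyl‑9‑methylene‑5β‑decalin; 27 14‑benzyloxy‑21β‑hydroxy‑12‑iodo ring‑D cyclohept‑12(14)‑en‑13‑one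
Product: 29 C11–C12‑linked seco compound (ring C open; 9β‑H; 27‑iodide; 14‑benzyloxy‑12(14)‑en‑13‑one), via alkylborane 28 (not isolated)
Conditions: 9‑BBN‑H, THF, 65 °C; then 27, Pd(dppf)Cl2 (10 mol %), AsPh3, Cs2CO3, DMF/H2O, 50 °C
Reagents that add atoms: none
Why: B‑alkyl Suzuki–Miyaura coupling; 9‑BBN‑H should add to the C9=C11 alkene with boron at C11 and hydrogen at C9 from the β face (the α face is flanked by the axial C1 and C27 methylenes), setting 9β‑H, and the primary alkylborane then couples with the vinyl iodide, which inserts palladium far faster than the neopentyl iodide.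

**Step 21**
Reactants: 29 C11–C12‑linked seco compound
Product: 30 14β‑O‑benzyl ether of the target (rings A–E closed; 12α‑H)
Conditions: Bu3SnH (slow addition), azobisisobutyronitrile (cat.), PhH (high dilution), 80 °C
Reagents that add atoms: none
Why: Proposed new method: the tin radical abstracts iodine from C27 and the nucleophilic neopentyl radical should add 6‑endo‑trig to C14, the β‑carbon of the 3‑benzyloxy enone (5‑exo attack at the α‑carbon C12 is electronically and sterically disfavoured), after which the C12 α‑keto radical takes hydrogen from the stannane; the closest known reaction types are tin hydride 6‑endo cyclizations onto α‑tethered cycloalkenones and radical additions to the oxygen‑bearing carbon of β‑alkoxyacrylates and vinylogous esters; in the chair‑like transition state imposed by the cis B/C fusion, C15 (anti to C11 across the former double bond) becomes equatorial and the benzyloxy group axial on the β face, which sets C14, and the enolizable C12 should settle with C13 equatorial (12α‑H, trans C/D).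

**Step 22**
Reactants: 30 14β‑O‑benzyl ether of the target
Product: 31 CNP0259231.1 (target)
Conditions: H2 (1 atm), Pd(OH)2/C, EtOAc/EtOH, rt; then Et3N, MeOH, rt
Reagents that add atoms: none
Why: Hydrogenolysis of the tertiary benzyl ether under neutral conditions frees the 14β‑hydroxyl without β‑elimination, and the mild amine treatment should equilibrate any 12‑epimer to the diequatorial trans C/D β‑hydroxy ketone.

**Compound list**
1 | 4‑methylpent‑1‑en‑3‑one | CC(C)C(=O)C=C | starting material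
2 | 3‑(TBS‑oxy)‑4‑methylpenta‑1,3‑diene | CC(C)=C(O[Si](C)(C)C(C)(C)C)C=C | intermediate
3 | (S)‑(+)‑carvone | CC1=CC[C@H](C(C)=C)CC1=O | starting material
4 | 3‑(TBS‑oxy)‑7β‑isopropenyl‑4,4,10β‑trimethyl‑5β‑decal‑2‑en‑9‑one | CC(C)(C)[Si](C)(C)OC1=CC[C@@]2(C)[C@H](C[C@H](C(C)=C)CC2=O)C1(C)C | intermediate
5 | lithium C8=C9 enolate of 4 (not isolated) | CC(C)(C)[Si](C)(C)OC1=CC[C@@]2(C)[C@H](C[C@H](C(C)=C)C=C2O[Li])C1(C)C | intermediate
6 | 3‑(TBS‑oxy)‑7β‑isopropenyl‑4,4,8α,10β‑tetramethyl‑5β‑decal‑2‑en‑9‑one | CC(C)(C)[Si](C)(C)OC1=CC[C@@]2(C)[C@H](C[C@H](C(C)=C)[C@@H](C)C2=O)C1(C)C | intermediate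
7 | lithium C8=C9 enolate of 6 (not isolated) | CC(C)(C)[Si](C)(C)OC1=CC[C@@]2(C)[C@H](C[C@H](C(C)=C)C(C)=C2O[Li])C1(C)C | intermediate
8 | 3‑(TBS‑oxy)‑8α‑(hydroxymethyl)‑7β‑isopropenyl‑4,4,8β,10β‑tetramethyl‑5β‑decal‑2‑en‑9‑one (not isolated) | CC(C)(C)[Si](C)(C)OC1=CC[C@@]2(C)[C@H](C[C@H](C(C)=C)[C@@](C)(CO)C2=O)C1(C)C | intermediate
9 | 8α‑(hydroxymethyl)‑7β‑isopropenyl‑4,4,8β,10β‑tetramethyl‑5β‑decalin‑3,9‑dione | O=C1CC[C@@]2(C)[C@H](C[C@H](C(C)=C)[C@@](C)(CO)C2=O)C1(C)C | intermediate
10 | 7β‑(1‑hydroperoxy‑1‑methoxyethyl) analogue of 9 (not isolated; epimers at the peroxy carbon) | O=C1CC[C@@]2(C)[C@H](C[C@H](C(C)(OC)OO)[C@@](C)(CO)C2=O)C1(C)C | intermediate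
11 | 8α‑(hydroxymethyl)‑4,4,8β,10β‑tetramethyl‑5β‑decalin‑3,9‑dione | O=C1CC[C@@]2(C)[C@H](CC[C@@](C)(CO)C2=O)C1(C)C | intermediate
12 | 8α‑(iodomethyl)‑4,4,8β,10β‑tetramethyl‑5β‑decalin‑3,9‑dione | O=C1CC[C@@]2(C)[C@H](CC[C@@](C)(CI)C2=O)C1(C)C | intermediate
13 | 3β‑hydroxy‑8α‑(iodomethyl)‑4,4,8β,10β‑tetramethyl‑5β‑decalin‑9‑one | O[C@H]1CC[C@@]2(C)[C@H](CC[C@@](C)(CI)C2=O)C1(C)C | intermediate
14 | 8α‑(iodomethyl)‑3β‑methoxy‑4,4,8β,10β‑tetramethyl‑5β‑decalin‑9‑one | CO[C@H]1CC[C@@]2(C)[C@H](CC[C@@](C)(CI)C2=O)C1(C)C | intermediate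
15 | 8α‑(iodomethyl)‑3β‑methoxy‑4,4,8β,10β‑tetramethyl‑9‑methylene‑5β‑decalin | CO[C@H]1CC[C@@]2(C)[C@H](CC[C@@](C)(CI)C2=C)C1(C)C | intermediate
16 | 7β‑isopropenyl‑4,4,10β‑trimethyl‑5β‑decalin‑3,9‑dione | O=C1CC[C@@]2(C)[C@H](C[C@H](C(C)=C)CC2=O)C1(C)C | intermediate
17 | 7β‑(1‑hydroperoxy‑1‑methoxyethyl) analogue of 16 (not isolated; epimers at the peroxy carbon) | O=C1CC[C@@]2(C)[C@H](C[C@H](C(C)(OC)OO)CC2=O)C1(C)C | intermediate
18 | 17α‑H‑18α,22,22‑trimethyl bicyclic 13,21‑dione | O=C1CC[C@@]2(C)[C@H](CCCC2=O)C1(C)C | intermediate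
19 | 21β‑hydroxy‑17α‑H‑18α,22,22‑trimethyl bicyclic 13‑ketone | O=C1CCC[C@@H]2C(C)(C)[C@H](O)CC[C@]12C | intermediate
20 | 13,21β‑bis(TMS‑oxy) bicyclic 13(14)‑ene | C[Si](C)(C)OC1=CCC[C@@H]2C(C)(C)[C@H](O[Si](C)(C)C)CC[C@]12C | intermediate
21 | 13,14‑methano‑13,21β‑bis(TMS‑oxy) bicycle | C[Si](C)(C)O[C@]12C[C@H]1CC[C@@H]3C(C)(C)[C@H](O[Si](C)(C)C)CC[C@]23C | intermediate
22 | 14‑chloro‑21β‑hydroxy ring‑D cycloheptan‑13‑one (not isolated; C14 epimers) | O=C1CC(Cl)CC[C@@H]2C(C)(C)[C@H](O)CC[C@]12C | intermediate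
23 | 21β‑hydroxy ring‑D cyclohept‑12(14)‑en‑13‑one | O=C1C=CCC[C@@H]2C(C)(C)[C@H](O)CC[C@]12C | intermediate
24 | 12,14‑epoxy‑21β‑hydroxy ring‑D cycloheptan‑13‑one | O=C1[C@H]2O[C@H]2CC[C@@H]3C(C)(C)[C@H](O)CC[C@]13C | intermediate
25 | 21β‑hydroxy ring‑D cycloheptane‑1,3‑dione (C13, C14) | O=C1CC(=O)CC[C@@H]2C(C)(C)[C@H](O)CC[C@]12C | intermediate
26 | 14‑benzyloxy‑21β‑hydroxy ring‑D cyclohept‑12(14)‑en‑13‑one | O=C1C=C(OCc2ccccc2)CC[C@@H]2C(C)(C)[C@H](O)CC[C@]12C | intermediate
27 | 14‑benzyloxy‑21β‑hydroxy‑12‑iodo ring‑D cyclohept‑12(14)‑en‑13‑one | O=C1C(I)=C(OCc2ccccc2)CC[C@@H]2C(C)(C)[C@H](O)CC[C@]12C | intermediate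
28 | B‑(C11)‑alkyl‑9‑BBN from 15 (9β‑H; not isolated) | CO[C@H]1CC[C@@]2(C)[C@H](CC[C@@](C)(CI)[C@H]2CB2C3CCCC2CCC3)C1(C)C | intermediate
29 | C11–C12‑linked seco compound (ring C open) | CO[C@H]1CC[C@@]2(C)[C@H](CC[C@@](C)(CI)[C@H]2CC2=C(OCc3ccccc3)CC[C@@H]3C(C)(C)[C@H](O)CC[C@]3(C)C2=O)C1(C)C | intermediate
30 | 14β‑O‑benzyl ether of the target | CO[C@H]1CC[C@@]2(C)[C@H](CC[C@@]3(C)C[C@@]4(OCc6ccccc6)CC[C@@H]5C(C)(C)[C@H](O)CC[C@]5(C)C(=O)[C@@H]4C[C@H]32)C1(C)C | intermediate
31 | CNP0259231.1 | CO[C@H]1CC[C@@]2(C)[C@H](CC[C@@]3(C)C[C@@]4(O)CC[C@@H]5C(C)(C)[C@H](O)CC[C@]5(C)C(=O)[C@@H]4C[C@H]32)C1(C)C | target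

**Step count and risks**
Total step count: 22. Longest linear sequence: 15 steps (steps 1, 2, 10–19, 20–22).

Steps most likely to fail:

1. Step 21 (Proposed new method). The C27 radical may be reduced before it adds to the fully substituted C14, or may close 5‑exo at C12. The fallback sets out from 29 and comes back at 31 by polar chemistry. Aqueous HCl in THF should hydrolyse the benzyl enol ether to the 2‑alkylcycloheptane‑1,3‑dione F2. PhNTf2 and Et3N should triflate the less hindered oxygen to give the vinylogous triflate F3. A nickel‑catalysed intramolecular reductive alkyl iodide–vinyl triflate coupling (NiBr2·glyme, 4,4′‑di‑tert‑butyl‑2,2′‑bipyridine, Mn, DMA) should close ring C to the tetrasubstituted enone F4. Nucleophilic epoxidation (t‑BuOOH, DBU) on the β face should give the epoxy ketone F5, whose Cα–O bond SmI2 (THF/MeOH, −78 °C) should cleave to give 31.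

2. Step 2. Bond formation between the fully substituted diene terminus and the enone β‑carbon may be sluggish, or the reaction may stop after the first (Michael) bond with loss of the silyl group. The fallback sets out from 2 and 3 and comes back at 4 in two ionic stages. A TiCl4‑mediated Mukaiyama–Michael addition (CH2Cl2, −78 °C, aqueous work‑up) should give the open‑chain diketone F1, again anti to the isopropenyl group. TBSOTf and Et3N should then silylate the ring ketone towards C10 and close ring A by intramolecular Mukaiyama–Michael addition to the vinyl ketone, with silyl transfer to the C3 oxygen.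

3. Step 9. Carbonyl olefination may fail at the C9 ketone, which lies between two quaternary carbons. The fallback sets out from 14 and comes back at 15. MeMgBr with CeCl3 (THF, −78 °C → 0 °C) should add from the β face to give the tertiary carbinol F6. Dehydration with the Burgess reagent (PhH, 50 °C) can only give the exocyclic alkene, because C8 and C10 carry no hydrogen.

**Further compounds**
F1 | step 2 | 2‑methyl‑3‑(2‑methyl‑3‑oxopent‑4‑en‑2‑yl)‑5‑isopropenylcyclohexanone (side chain trans to isopropenyl; C2 epimers) | C=CC(=O)C(C)(C)[C@H]1C[C@H](C(C)=C)CC(=O)C1C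
F2 | step 21 | 2‑alkylcycloheptane‑1,3‑dione from 29 (C12 stereolabile) | CO[C@H]1CC[C@@]2(C)[C@H](CC[C@@](C)(CI)[C@H]2CC2C(=O)CC[C@@H]3C(C)(C)[C@H](O)CC[C@]3(C)C2=O)C1(C)C
F3 | step 21 | 14‑triflyloxy‑12(14)‑en‑13‑one (vinylogous triflate) | CO[C@H]1CC[C@@]2(C)[C@H](CC[C@@](C)(CI)[C@H]2CC2=C(OS(=O)(=O)C(F)(F)F)CC[C@@H]3C(C)(C)[C@H](O)CC[C@]3(C)C2=O)C1(C)C
F4 | step 21 | pentacyclic 12(14)‑en‑13‑one (ring C closed) | CO[C@H]1CC[C@@]2(C)[C@H](CC[C@@]3(C)CC4=C(C[C@H]32)C(=O)[C@@]5(C)CC[C@@H](O)C(C)(C)[C@H]5CC4)C1(C)C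
F5 | step 21 | 12β,14β‑epoxy‑13‑ketone | CO[C@H]1CC[C@@]2(C)[C@H](CC[C@@]3(C)C[C@@]4(O6)CC[C@@H]5C(C)(C)[C@H](O)CC[C@]5(C)C(=O)[C@@]46C[C@H]32)C1(C)C
F6 | step 9 | 9α‑hydroxy‑8α‑(iodomethyl)‑3β‑methoxy‑4,4,8β,9β,10β‑pentamethyl‑5β‑decalin | CO[C@H]1CC[C@@]2(C)[C@H](CC[C@@](C)(CI)[C@@]2(C)O)C1(C)C
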